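# Proposed synthesis of CNP0242386.1 via a three-component conjugate addition–aldol on (5S)-5-menthyloxy-2(5H)-furanone

## Structural features

The target joins two oxygen heterocycles through a single benzylic methylene. One is a 2,3,4-trisubstituted tetrahydrofuran (C2 3-hydroxy-4-methoxyphenyl, C3 hydroxymethyl, C4 CH2–aryl). The other is a 2-aryl-3-hydroxymethyl-4-methoxy-2,3-dihydrobenzofuran, attached through its C6.

The tetrahydrofuran carries three contiguous stereocentres (2R,3S,4S; 2,3-trans, 3,4-cis) and the dihydrobenzofuran two (2S,3R; trans). The two clusters are insulated by the CH2–arene link, so neither can steer the other and each must be set in the absolute sense.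

Ring A of the dihydrobenzofuran is 1,2,3,5-tetrasubstituted: C3a lies between the ring oxygen on C7a and the methoxy group on C4, and the carbon substituent on C6 is meta to both oxygens.

Both aryl-bearing ring carbons are para-oxygenated benzylic ethers. They ionise under acid, and positions C5 and C7 of ring A are nucleophilic enough to capture the tetrahydrofuran C2 cation in a six-membered carbocyclisation. The benzylic C–O bonds are also open to hydrogenolysis, and the phenol para to the dihydrobenzofuran C2–O bond opens a quinone methide pathway under base.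

The real difficulty is the 3,4-cis pair in the correct absolute sense, made while two different aryl-bearing units are attached to C3 and C4 through one carbon each.

The key step exploits the fact that tetrahydrofuran C3 and C4, with the hydroxymethyl carbon, C5 and the benzylic methylene, are the alpha carbon, beta carbon, carbonyl carbon, acetal carbon and beta-nucleophile of a 5-alkoxybutenolide. C2 is then an aldehyde carbon that traps the enolate.

## Logic of the disconnections

**31 to 30.** Only O–Si bonds are cut. All three silyl groups are removed together at the end because fluoride is the one reagent that leaves two benzylic ethers untouched. The forward step must avoid a free phenoxide para to the dihydrobenzofuran C2–O bond, hence buffering.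

**30 to 29.** The O1–C2 bond of the tetrahydrofuran is cut. C2 is a para-methoxybenzylic carbon, so it can be closed from a carbinol through its cation, and its configuration is then dictated by C3. This removes one ring and one stereocentre that would otherwise need separate control. The forward step must keep oxygen capture kinetic so that ring A does not take the cation.

**29 to 28 to 27.** No skeletal bond is cut. The two CH2OH carbons of 29 are the carbonyl and acetal carbons of lactone 28, and the benzylic methylene is the dithioketal carbon of 27. These are exactly the functional groups that a conjugate addition–aldol leaves behind. The forward steps need a desulfurisation that spares benzylic C–O bonds and a hydride reduction that releases 4.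

**27 to 24, 5 and 7.** Two C–C bonds are cut: lactone C4 to the dithioketal carbon, and lactone C3 to the carbinol carbon. The molecule falls into three pieces of comparable size, and the two stereocentres that matter are relayed from the acetal centre of 5. The forward step needs 1,4-selectivity, attack anti to the menthyloxy group, and trans trapping of the enolate.

**5 to 3 and 4; 3 to 1.** The acetal C–O bond is cut, then the butenolide is traced to a furan by oxidative loss of its formyl carbon. 4 serves as auxiliary and as the handle for crystallisation. The forward acetalisation gives both epimers, so it relies on crystallisation with acid re-equilibration.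

**7 to 6 and 18 to 17.** O–Si bonds only. Triisopropylsilyl is chosen for both phenols because they must pass through organolithium, hydride and acid steps.

**24 to 23 to 22.** The O–Si bond of the primary alcohol and the two C–S bonds are cut. The thioacetal is made from the aldehyde first and the primary alcohol silylated afterwards, since the Lewis acid of the first operation would strip a primary silyl ether.

**22 to 21.** The O1–C2 bond of the dihydrobenzofuran is cut, and the aldehyde and ring A phenol are re-masked. C2 is again a para-oxygenated benzylic carbon that closes through its cation, trans to C3. What remains is an acyclic 1,3-diol in which only C3 has to be controlled. The forward step combines three acid-triggered events and must not disturb C3.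

**21 to 20 to 16 and 18.** The C2–C3 bond is cut as an aldol bond, and the primary alcohol is taken back to an acyl oxazolidinone. The auxiliary sets the alpha carbon, the only centre that has to persist. The forward aldol needs a hindered di-ortho-substituted arylacetyl enolate to react cleanly.

**16 to 13 and 14; 13 to 12 to 10.** The N-acyl bond is cut, then the bond between ring A and its CH2 arm. The ring position between the two oxygens is the one that directed lithiation reaches selectively, and ethylene oxide supplies both carbons of the arm. The forward lithiation needs the C6 carbon masked against butyllithium.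

**10 to 9 to 8.** C–O bonds of the methoxymethyl ether and of the cyclic acetal are cut. The first group directs the metalation and the second hides the aldehyde, and both fall off in the step that makes 22.

## Other disconnections considered

**Alternative 1:** The cut goes through ring A itself. The arene bonds C7a–C3a, C7a–C7 and C4–C5 would be formed together by heating cyclobutenone A2, which carries the finished tetrahydrofuran on a methylene arm, with siloxyalkyne A3, which carries the future C2 and C3 as a protected 1,3-diol. The sequence is ring opening to a vinylketene, [2+2] addition to the alkyne, a second ring opening and a six-electron closure, giving phenol A1.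

- In its favour: the substitution pattern of ring A, including the carbon between the two oxygens, is fixed by the pericyclic sequence and needs no directed metalation. On this point it is better than the chosen plan. The union is neutral, cation-free and very late.
- Against it here: A2 presupposes a complete, enantiopure tetrahydrofuran, which would still have to come from chemistry like the chosen key step. A3 needs an enantiopure anti-1,3-diol and a sensitive ynol ether. After the benzannulation, A1 still requires closure of the dihydrobenzofuran by substitution at a para-alkoxybenzylic carbinol (inversion can leak to ionisation), exchange of the silyloxy group for methoxy, and hydrogenolytic debenzylation next to two benzylic ethers.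
- Comparison: equal or better in structural logic at ring A and equal in mechanistic safety at the union, but clearly longer. It adds a second strategy on top of the butenolide chemistry instead of replacing it.

**Alternative 2:** The same O1–C2 bond is cut, but from the methylene oxidation level. DDQ would abstract hydride from the para-methoxybenzylic CH2 of dibenzylbutanediol A5 and the primary hydroxyl in the 1,4-position would trap the cation to give bis(aryl acetate) A4.

- In its favour: A5 comes from a conjugate addition–alkylation on the same butenolide with a benzyl halide. There is no aldol, no carbinol epimers, no retro-aldol, and no benzylic carbinol exposed to nickel. In the coupling it is the equal of the chosen plan, and in the handling of the coupled product it is slightly better. The trans outcome at C2 rests on the same cation, so stereocontrol is equal, and the count after the coupling is equal or one step shorter.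
- Against it here: DDQ dehydrogenates 2-aryl-2,3-dihydrobenzofurans to benzofurans, and the dihydrobenzofuran C2–H is benzylic and alpha to oxygen. Three free primary hydroxyls are present. The same cation can still be taken by ring A, an equal risk. The acetates add a protection and a deprotection.
- Comparison: the chosen plan brings the C2 oxygen in with the aldehyde and never needs an oxidant in the presence of the dihydrobenzofuran, which is the safer chemoselectivity.

**Alternative 3:** The cut is the C3–C3a bond of the dihydrobenzofuran. PhI(OAc)2 with H2SO4 in trimethyl orthoformate would convert (S)-flavanone A7 into its enol ether, place the iodine reagent on flavanone C3 and trigger a 1,2-shift of the ring A carbon from C4 to C3. The pyranone contracts to trans ester A6 and C4 is expelled as the ester carbon.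

- In its favour: ring A comes from a phloroglucinol-type ketone in which the acyl-bearing carbon is already flanked by two oxygens. That is better than the chosen route, which needs a directed metalation. The trans relationship is relayed stereospecifically from one stereocentre with no free benzylic cation next to C3, again better than the acid closure of step 12. No auxiliary is needed.
- Against it here: an enantiopure flavanone is required, and flavanones open to chalcones under acid, so the stereocentre is at risk in a strongly acidic, oxidising medium that also threatens the aryl silyl ether. C6 arrives as a benzyloxy group and must be converted into carbon (debenzylation, triflation, palladium-catalysed carbonylation and redox adjustment, about four steps). The alternative supplies only the fragment and still needs the chosen key step.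
- Comparison: the step count for the fragment is about equal. The risk moves from a cationic ring closure to the configurational stability of A7 and to a late aryl C–O to C–C exchange.

Key step: step 15

## Remarks before the steps

- **Assumption.** Ring A is drawn from 3-hydroxy-5-methoxybenzaldehyde (8), a catalogue compound, because the C6 carbon is needed at the aldehyde level. Starting from the corresponding methyl benzoate would add two redox steps.
- **Configuration check.** The (5S) acetal of 5 with anti addition and trans trapping gives (3R,4S,5S)-27, which maps onto (3S,4S) in the tetrahydrofuran. The dihydrobenzofuran is (2S,3R) throughout. No constitution or configuration needed correction.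
- **Design choices for the precursor.** Both phenols are carried as triisopropylsilyl ethers and only the primary alcohol as a tert-butyldimethylsilyl ether. The thioacetal is made before that primary alcohol is silylated.
- **Carbinol epimers.** The carbinol carbon of 27, 28 and 29 is expected as a mixture of epimers. Both are carried on, and the list shows the (R) epimer.

## Route

Step 1
Reactants: 1 furfural
Product: 3 5-hydroxy-2(5H)-furanone (racemic), via furfural endoperoxide 2 (not isolated)
Conditions: O2, hν (visible), rose bengal disodium salt (C20H2Cl4I4Na2O5, cat.), MeOH, 20 °C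
Reagents that add atoms: dioxygen, O=O
Why: Singlet-oxygen [4+2] cycloaddition to the furan gives the endoperoxide, which methanol opens with loss of the formyl carbon as methyl formate; this is the known photooxygenation of 2-furaldehyde to the hydroxybutenolide.

Step 2
Reactants: 3 5-hydroxy-2(5H)-furanone; 4 (+)-menthol
Product: 5 (5S)-5-[(1S,2R,5S)-menthyloxy]-2(5H)-furanone
Conditions: CSA (cat.), toluene, reflux, Dean–Stark; crystallisation from petroleum ether, mother liquor re-equilibrated with CSA
Reagents that add atoms: none
Why: Acid-catalysed acetalisation gives both C5 epimers; the (5S) epimer should crystallise, and since the acetal carbon epimerises under the same acid the mother liquor can be re-equilibrated and crystallised again (crystallisation-driven resolution of the acetal centre).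

Step 3
Reactants: 6 isovanillin
Product: 7 4-methoxy-3-(triisopropylsilyloxy)benzaldehyde
Conditions: TIPSCl, imidazole, DMF, 20 °C
Reagents that add atoms: chlorotriisopropylsilane, CC(C)[Si](Cl)(C(C)C)C(C)C
Why: Standard silylation of a phenol; the triisopropylsilyl ether is chosen because it must later survive a lithium alkoxide, LiAlH4 and a Brønsted acid.

Step 4
Reactants: 8 3-hydroxy-5-methoxybenzaldehyde
Product: 9 3-(5,5-dimethyl-1,3-dioxan-2-yl)-5-methoxyphenol
Conditions: 2,2-dimethylpropane-1,3-diol, TsOH·H2O (cat.), toluene, reflux, Dean–Stark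
Reagents that add atoms: 2,2-dimethylpropane-1,3-diol, OCC(C)(C)CO
Why: Acid-catalysed acetalisation with azeotropic removal of water; the six-membered neopentyl acetal tolerates butyllithium and the buffered oxidation of step 7 better than an open-chain acetal.

Step 5
Reactants: 9 3-(5,5-dimethyl-1,3-dioxan-2-yl)-5-methoxyphenol
Product: 10 2-[3-methoxy-5-(methoxymethoxy)phenyl]-5,5-dimethyl-1,3-dioxane
Conditions: MOMCl, iPr2NEt, CH2Cl2, 0 → 20 °C
Reagents that add atoms: chloromethyl methyl ether, COCCl
Why: O-Alkylation of the phenol; the methoxymethyl ether is both the protecting group and the directing group for the metalation in step 6.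

Step 6
Reactants: 10 2-[3-methoxy-5-(methoxymethoxy)phenyl]-5,5-dimethyl-1,3-dioxane
Product: 12 2-[4-(5,5-dimethyl-1,3-dioxan-2-yl)-2-methoxy-6-(methoxymethoxy)phenyl]ethanol, via ring A aryllithium 11 (not isolated)
Conditions: n-BuLi, THF, 0 °C; ethylene oxide (THF solution), 0 → 20 °C; aq. NH4Cl
Reagents that add atoms: ethylene oxide, C1CO1
Why: Directed ortho-metalation: the ring hydrogen flanked by the methoxymethoxy and methoxy groups is the most acidic and is coordinated from both sides, so lithiation should occur there and not beside the acetal; the aryllithium then opens ethylene oxide by SN2 to give the two-carbon arm.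

Step 7
Reactants: 12 2-[4-(5,5-dimethyl-1,3-dioxan-2-yl)-2-methoxy-6-(methoxymethoxy)phenyl]ethanol
Product: 13 [4-(5,5-dimethyl-1,3-dioxan-2-yl)-2-methoxy-6-(methoxymethoxy)phenyl]acetic acid
Conditions: TEMPO (cat.), NaClO2, NaOCl (cat.), MeCN–phosphate buffer (pH 6.7), 35 °C
Reagents that add atoms: sodium chlorite, [Na+].[O-]Cl=O
Why: Nitroxyl-catalysed oxidation of the primary alcohol with chlorite as terminal oxidant gives the acid in one operation; the near-neutral buffer protects the acetal and the methoxymethyl ether, and only catalytic hypochlorite is present, which limits ring chlorination.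

Step 8
Reactants: 13 [4-(5,5-dimethyl-1,3-dioxan-2-yl)-2-methoxy-6-(methoxymethoxy)phenyl]acetic acid; 14 (S)-4-benzyl-2-oxazolidinone
Product: 16 (4S)-4-benzyl-3-{[4-(5,5-dimethyl-1,3-dioxan-2-yl)-2-methoxy-6-(methoxymethoxy)phenyl]acetyl}-1,3-oxazolidin-2-one, via mixed pivalic anhydride 15 (not isolated)
Conditions: PivCl, Et3N, THF, −20 °C; then LiCl, 14, −20 → 20 °C
Reagents that add atoms: none
Why: N-Acylation of the oxazolidinone through the mixed pivalic anhydride, assisted by LiCl; no stereocentre is formed and the acid is never stored in free form, which protects the acetal.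

Step 9
Reactants: 17 vanillin
Product: 18 3-methoxy-4-(triisopropylsilyloxy)benzaldehyde
Conditions: TIPSCl, imidazole, DMF, 20 °C
Reagents that add atoms: chlorotriisopropylsilane, CC(C)[Si](Cl)(C(C)C)C(C)C
Why: Standard silylation of a phenol; the silyloxy group stays para to the future benzylic carbon, where it still stabilises the cation needed in step 12.

Step 10
Reactants: 16 (4S)-4-benzyl-3-{[4-(5,5-dimethyl-1,3-dioxan-2-yl)-2-methoxy-6-(methoxymethoxy)phenyl]acetyl}-1,3-oxazolidin-2-one; 18 3-methoxy-4-(triisopropylsilyloxy)benzaldehyde
Product: 20 (4S)-4-benzyl-3-{(2S,3S)-2-[4-(5,5-dimethyl-1,3-dioxan-2-yl)-2-methoxy-6-(methoxymethoxy)phenyl]-3-hydroxy-3-[3-methoxy-4-(triisopropylsilyloxy)phenyl]propanoyl}-1,3-oxazolidin-2-one, via dibutylboron Z-enolate 19 (not isolated)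
Conditions: Bu2BOTf, iPr2NEt, CH2Cl2, −78 → 0 °C; 18, −78 → 0 °C; pH 7 buffer, MeOH, H2O2, 0 °C
Reagents that add atoms: none
Why: Evans syn-aldol reaction: soft enolisation gives the (Z)-boron enolate, and in the closed Zimmerman–Traxler transition state the aldehyde meets the enolate face opposite the benzyl group of the auxiliary, which fixes the alpha carbon as (S), the later C3 of the dihydrobenzofuran; the carbinol centre (S) follows from the syn relationship but is not needed later.

Step 11
Reactants: 20 (4S)-4-benzyl-3-{(2S,3S)-2-[4-(5,5-dimethyl-1,3-dioxan-2-yl)-2-methoxy-6-(methoxymethoxy)phenyl]-3-hydroxy-3-[3-methoxy-4-(triisopropylsilyloxy)phenyl]propanoyl}-1,3-oxazolidin-2-one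
Product: 21 (1S,2R)-2-[4-(5,5-dimethyl-1,3-dioxan-2-yl)-2-methoxy-6-(methoxymethoxy)phenyl]-1-[3-methoxy-4-(triisopropylsilyloxy)phenyl]propane-1,3-diol
Conditions: LiBH4, MeOH (1 equiv), THF, 0 °C
Reagents that add atoms: none
Why: Hydride cleavage of the imide at the exocyclic carbonyl gives the primary alcohol and releases the auxiliary for recovery; the acetal, the silyl ether and both stereocentres are not touched (the alpha carbon becomes R only through the change in CIP priorities).

Step 12
Reactants: 21 (1S,2R)-2-[4-(5,5-dimethyl-1,3-dioxan-2-yl)-2-methoxy-6-(methoxymethoxy)phenyl]-1-[3-methoxy-4-(triisopropylsilyloxy)phenyl]propane-1,3-diol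
Product: 22 (2S,3R)-3-(hydroxymethyl)-4-methoxy-2-[3-methoxy-4-(triisopropylsilyloxy)phenyl]-2,3-dihydro-1-benzofuran-6-carbaldehyde
Conditions: HCl (ca. 1 M), MeOH–THF, 45 °C; then H2O, 20 °C
Reagents that add atoms: water, O
Why: Acid removes the methoxymethyl group and exchanges the acetal, and the para-siloxybenzylic carbinol ionises; methanol holds the cation reversibly as its methyl ether until the freed phenol closes the five-membered ring (5-exo capture of a benzylic cation, the usual phenylcoumaran closure), and because the new C2–O bond can re-ionise the 2,3-trans isomer with the aryl group away from the C3 hydroxymethyl group should result, while C3 keeps the configuration set in step 10; water then liberates the aldehyde.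

Step 13
Reactants: 22 (2S,3R)-3-(hydroxymethyl)-4-methoxy-2-[3-methoxy-4-(triisopropylsilyloxy)phenyl]-2,3-dihydro-1-benzofuran-6-carbaldehyde
Product: 23 {(2S,3R)-6-[bis(phenylthio)methyl]-4-methoxy-2-[3-methoxy-4-(triisopropylsilyloxy)phenyl]-2,3-dihydro-1-benzofuran-3-yl}methanol
Conditions: PhSH (2.5 equiv), BF3·OEt2 (0.3 equiv), CH2Cl2, −30 → 0 °C
Reagents that add atoms: thiophenol, Sc1ccccc1
Why: Lewis-acid-catalysed thioacetalisation of an aromatic aldehyde; it is run while the primary alcohol is still free because BF3 would remove a primary silyl ether, and cold with substoichiometric acid so that the aldehyde reacts before the benzylic aryl ether can ionise.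

Step 14
Reactants: 23 {(2S,3R)-6-[bis(phenylthio)methyl]-4-methoxy-2-[3-methoxy-4-(triisopropylsilyloxy)phenyl]-2,3-dihydro-1-benzofuran-3-yl}methanol
Product: 24 (2S,3R)-6-[bis(phenylthio)methyl]-3-[(tert-butyldimethylsilyloxy)methyl]-4-methoxy-2-[3-methoxy-4-(triisopropylsilyloxy)phenyl]-2,3-dihydro-1-benzofuran
Conditions: TBSCl, imidazole, DMF, 20 °C
Reagents that add atoms: tert-butylchlorodimethylsilane, CC(C)(C)[Si](C)(C)Cl
Why: Standard silylation of the only free hydroxyl, so that the dithioacetal C–H is the single acidic site in the key step.

Step 15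
Reactants: 24 (2S,3R)-6-[bis(phenylthio)methyl]-3-[(tert-butyldimethylsilyloxy)methyl]-4-methoxy-2-[3-methoxy-4-(triisopropylsilyloxy)phenyl]-2,3-dihydro-1-benzofuran; 5 (5S)-5-[(1S,2R,5S)-menthyloxy]-2(5H)-furanone; 7 4-methoxy-3-(triisopropylsilyloxy)benzaldehyde
Product: 27 (3R,4S,5S)-4-[aryl-bis(phenylthio)methyl]-3-{(R)-hydroxy[4-methoxy-3-(triisopropylsilyloxy)phenyl]methyl}-5-[(1S,2R,5S)-menthyloxy]dihydrofuran-2(3H)-one (aryl = the silylated dihydrobenzofuran-6-yl unit of 24), via lithiated dithioacetal 25 (not isolated), via lithium lactone enolate 26 (not isolated)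
Conditions: n-BuLi (1.05 equiv), THF, −78 °C; 5, −78 °C; 7, −78 °C; AcOH, −78 °C
Reagents that add atoms: none
Why: Butyllithium removes the only acidic proton of 24, the one between the two sulfur atoms and the arene, to give the soft sulfur-stabilised benzylic anion 25. This anion adds 1,4 to 5 (tandem conjugate addition–aldol, the known three-component reaction of lithiated aryl dithioacetals with 5-alkoxybutenolides); the menthyloxy group on the acetal carbon shields one face of the flat lactone, so the nucleophile enters anti to it and the new beta centre (lactone C4, S) is controlled by the (5S) acetal centre. The lithium enolate 26 is not protonated but trapped in the same flask by the non-enolisable aldehyde 7, which approaches the face opposite the very large bis(phenylthio)benzyl group, so C3 is set trans to C4 (3R) by the centre formed a moment before. The carbinol centre is not reliably controlled and both epimers are expected, which is harmless because that carbon is ionised in step 18. No ring is closed; two C–C bonds are formed, from the dithioketal carbon to lactone C4 and from the carbinol carbon to lactone C3. The step needs 1,4- over 1,2-selectivity, secured by the soft and hindered anion, facial selectivity at the beta carbon, secured by the acetal substituent, and trans trapping, secured by the bulk of the new substituent. A cold acetic acid quench keeps the lithium aldolate from reverting.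

Step 16
Reactants: 27 (3R,4S,5S)-4-[aryl-bis(phenylthio)methyl]-3-{(R)-hydroxy[4-methoxy-3-(triisopropylsilyloxy)phenyl]methyl}-5-menthyloxydihydrofuran-2(3H)-one
Product: 28 (3R,4S,5S)-4-(arylmethyl)-3-{(R)-hydroxy[4-methoxy-3-(triisopropylsilyloxy)phenyl]methyl}-5-[(1S,2R,5S)-menthyloxy]dihydrofuran-2(3H)-one
Conditions: Raney Ni (W-2, washed to neutrality), EtOH–THF, 20 °C
Reagents that add atoms: none
Why: Reductive desulfurisation of both C–S bonds on the nickel surface turns the dithioketal carbon into the benzylic methylene; neutral Raney Ni at room temperature is used so that the benzylic carbinol and the benzylic ethers are not hydrogenolysed and the aldol is not reversed; no stereocentre is touched.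

Step 17
Reactants: 28 (3R,4S,5S)-4-(arylmethyl)-3-{(R)-hydroxy[4-methoxy-3-(triisopropylsilyloxy)phenyl]methyl}-5-menthyloxydihydrofuran-2(3H)-one
Product: 29 (2S,3S)-3-(arylmethyl)-2-{(R)-hydroxy[4-methoxy-3-(triisopropylsilyloxy)phenyl]methyl}butane-1,4-diol
Conditions: LiAlH4, THF, 0 → 20 °C; Rochelle salt work-up
Reagents that add atoms: none
Why: LiAlH4 reduces the lactone carbonyl to CH2OH and the acetal carbon, through lactol and aldehyde, to the second CH2OH with release of menthol; the two ring stereocentres are not epimerisable once the carbonyl is gone.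

Step 18
Reactants: 29 (2S,3S)-3-(arylmethyl)-2-{(R)-hydroxy[4-methoxy-3-(triisopropylsilyloxy)phenyl]methyl}butane-1,4-diol
Product: 30 tris-silyl ether of the target: (2R,3S,4S)-tetrahydrofuran with aryl O-triisopropylsilyl groups on both phenols and the tert-butyldimethylsilyl ether on the dihydrobenzofuran hydroxymethyl group
Conditions: CSA (0.1–0.2 equiv), CH2Cl2, −20 → 0 °C; Et3N quench
Reagents that add atoms: none
Why: Mild acid ionises only the para-methoxybenzylic carbinol, and the primary hydroxyl that stems from the former acetal carbon captures the cation in a 5-exo closure (the other primary hydroxyl could only form an oxetane); the aryl group ends up trans to the C3 hydroxymethyl group, which sets C2 as (R) whichever carbinol epimer is used, and catalytic acid at low temperature keeps the closure kinetic so that ring A does not take the cation.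

Step 19
Reactants: 30 tris-silyl ether of the target
Product: 31 target, {(2S,3R)-2-(4-hydroxy-3-methoxyphenyl)-6-{[(3S,4S,5R)-5-(3-hydroxy-4-methoxyphenyl)-4-(hydroxymethyl)oxolan-3-yl]methyl}-4-methoxy-2,3-dihydro-1-benzofuran-3-yl}methanol
Conditions: TBAF, AcOH, THF, 0 → 20 °C
Reagents that add atoms: none
Why: Fluoride cleaves the two aryl silyl ethers and the primary silyl ether; buffering with acetic acid avoids a free phenoxide para to the dihydrobenzofuran C2–O bond and so closes off the quinone methide pathway.

## Compound list

1 | furfural | O=Cc1ccco1 | starting material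
2 | furfural endoperoxide (racemic) | O=CC12OOC(O1)C=C2 | intermediate
3 | 5-hydroxy-2(5H)-furanone (racemic) | OC1OC(=O)C=C1 | intermediate
4 | (+)-menthol | CC(C)[C@H]1CC[C@H](C)C[C@@H]1O | starting material
5 | (5S)-5-[(1S,2R,5S)-menthyloxy]-2(5H)-furanone | CC(C)[C@H]1CC[C@H](C)C[C@@H]1O[C@@H]1C=CC(=O)O1 | intermediate
6 | isovanillin | COc1ccc(C=O)cc1O | starting material
7 | 4-methoxy-3-(triisopropylsilyloxy)benzaldehyde | COc1ccc(C=O)cc1O[Si](C(C)C)(C(C)C)C(C)C | intermediate
8 | 3-hydroxy-5-methoxybenzaldehyde | COc1cc(O)cc(C=O)c1 | starting material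
9 | 3-(5,5-dimethyl-1,3-dioxan-2-yl)-5-methoxyphenol | COc1cc(O)cc(c1)C1OCC(C)(C)CO1 | intermediate
10 | 2-[3-methoxy-5-(methoxymethoxy)phenyl]-5,5-dimethyl-1,3-dioxane | COCOc1cc(OC)cc(c1)C1OCC(C)(C)CO1 | intermediate
11 | [4-(5,5-dimethyl-1,3-dioxan-2-yl)-2-methoxy-6-(methoxymethoxy)phenyl]lithium | [Li]c1c(OC)cc(cc1OCOC)C1OCC(C)(C)CO1 | intermediate
12 | 2-[4-(5,5-dimethyl-1,3-dioxan-2-yl)-2-methoxy-6-(methoxymethoxy)phenyl]ethanol | OCCc1c(OC)cc(cc1OCOC)C1OCC(C)(C)CO1 | intermediate
13 | [4-(5,5-dimethyl-1,3-dioxan-2-yl)-2-methoxy-6-(methoxymethoxy)phenyl]acetic acid | OC(=O)Cc1c(OC)cc(cc1OCOC)C1OCC(C)(C)CO1 | intermediate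
14 | (S)-4-benzyl-2-oxazolidinone | O=C1OC[C@H](Cc2ccccc2)N1 | starting material
15 | mixed pivalic anhydride of 13 | CC(C)(C)C(=O)OC(=O)Cc1c(OC)cc(cc1OCOC)C1OCC(C)(C)CO1 | intermediate
16 | (4S)-4-benzyl-3-(arylacetyl)oxazolidin-2-one | O=C(Cc1c(OC)cc(cc1OCOC)C1OCC(C)(C)CO1)N1[C@@H](Cc2ccccc2)COC1=O | intermediate
17 | vanillin | COc1cc(C=O)ccc1O | starting material
18 | 3-methoxy-4-(triisopropylsilyloxy)benzaldehyde | COc1cc(C=O)ccc1O[Si](C(C)C)(C(C)C)C(C)C | intermediate
19 | dibutylboron (Z)-enolate of 16 | CCCCB(CCCC)O/C(=C\c1c(OC)cc(cc1OCOC)C1OCC(C)(C)CO1)N1[C@@H](Cc2ccccc2)COC1=O | intermediate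
20 | (2S,3S)-syn-aldol imide | O=C(N1[C@@H](Cc2ccccc2)COC1=O)[C@@H](c1c(OC)cc(cc1OCOC)C1OCC(C)(C)CO1)[C@H](O)c1ccc(O[Si](C(C)C)(C(C)C)C(C)C)c(OC)c1 | intermediate
21 | (1S,2R)-1,2-diarylpropane-1,3-diol | OC[C@@H](c1c(OC)cc(cc1OCOC)C1OCC(C)(C)CO1)[C@H](O)c1ccc(O[Si](C(C)C)(C(C)C)C(C)C)c(OC)c1 | intermediate
22 | (2S,3R)-3-(hydroxymethyl)-4-methoxy-2-[3-methoxy-4-(triisopropylsilyloxy)phenyl]-2,3-dihydrobenzofuran-6-carbaldehyde | O=Cc1cc(OC)c2c(c1)O[C@H](c1ccc(O[Si](C(C)C)(C(C)C)C(C)C)c(OC)c1)[C@H]2CO | intermediate
23 | bis(phenylthio)acetal of 22 (free primary alcohol) | c1ccc(cc1)SC(Sc1ccccc1)c1cc(OC)c2c(c1)O[C@H](c1ccc(O[Si](C(C)C)(C(C)C)C(C)C)c(OC)c1)[C@H]2CO | intermediate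
24 | tert-butyldimethylsilyl ether of 23 (key-step precursor) | c1ccc(cc1)SC(Sc1ccccc1)c1cc(OC)c2c(c1)O[C@H](c1ccc(O[Si](C(C)C)(C(C)C)C(C)C)c(OC)c1)[C@H]2CO[Si](C)(C)C(C)(C)C | intermediate
25 | lithiated dithioacetal of 24 | [Li]C(Sc1ccccc1)(Sc1ccccc1)c1cc(OC)c2c(c1)O[C@H](c1ccc(O[Si](C(C)C)(C(C)C)C(C)C)c(OC)c1)[C@H]2CO[Si](C)(C)C(C)(C)C | intermediate
26 | lithium enolate of the 4,5-trans conjugate adduct | [Li]OC1=C[C@H](C(Sc2ccccc2)(Sc2ccccc2)c2cc(OC)c3c(c2)O[C@H](c2ccc(O[Si](C(C)C)(C(C)C)C(C)C)c(OC)c2)[C@H]3CO[Si](C)(C)C(C)(C)C)[C@@H](O[C@H]2C[C@@H](C)CC[C@@H]2C(C)C)O1 | intermediate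
27 | (3R,4S,5S)-3-[(R)-aryl(hydroxy)methyl]-4-[aryl-bis(phenylthio)methyl]-5-menthyloxybutyrolactone (carbinol epimer also expected) | O=C1O[C@H](O[C@H]2C[C@@H](C)CC[C@@H]2C(C)C)[C@@H](C(Sc2ccccc2)(Sc2ccccc2)c2cc(OC)c3c(c2)O[C@H](c2ccc(O[Si](C(C)C)(C(C)C)C(C)C)c(OC)c2)[C@H]3CO[Si](C)(C)C(C)(C)C)[C@@H]1[C@@H](O)c1ccc(OC)c(O[Si](C(C)C)(C(C)C)C(C)C)c1 | intermediate
28 | (3R,4S,5S)-3-[(R)-aryl(hydroxy)methyl]-4-(arylmethyl)-5-menthyloxybutyrolactone | O=C1O[C@H](O[C@H]2C[C@@H](C)CC[C@@H]2C(C)C)[C@@H](Cc2cc(OC)c3c(c2)O[C@H](c2ccc(O[Si](C(C)C)(C(C)C)C(C)C)c(OC)c2)[C@H]3CO[Si](C)(C)C(C)(C)C)[C@@H]1[C@@H](O)c1ccc(OC)c(O[Si](C(C)C)(C(C)C)C(C)C)c1 | intermediate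
29 | (2S,3S)-3-(arylmethyl)-2-[(R)-aryl(hydroxy)methyl]butane-1,4-diol | OC[C@@H](Cc1cc(OC)c2c(c1)O[C@H](c1ccc(O[Si](C(C)C)(C(C)C)C(C)C)c(OC)c1)[C@H]2CO[Si](C)(C)C(C)(C)C)[C@@H](CO)[C@@H](O)c1ccc(OC)c(O[Si](C(C)C)(C(C)C)C(C)C)c1 | intermediate
30 | tris-silyl ether of the target | COc1ccc([C@@H]2OC[C@@H](Cc3cc(OC)c4c(c3)O[C@H](c3ccc(O[Si](C(C)C)(C(C)C)C(C)C)c(OC)c3)[C@H]4CO[Si](C)(C)C(C)(C)C)[C@H]2CO)cc1O[Si](C(C)C)(C(C)C)C(C)C | intermediate
31 | CNP0242386.1 | COc1ccc([C@@H]2OC[C@@H](Cc3cc(OC)c4c(c3)O[C@H](c3ccc(O)c(OC)c3)[C@H]4CO)[C@H]2CO)cc1O | target

## Step count and risk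

Total: 19 steps. Longest linear sequence: 15 steps (steps 4 to 8 and 10 to 19, from 8).

**Step 15 (key step).**
- What may go wrong: incomplete or reversible conjugate addition of the very hindered anion, or slow trapping of the hindered enolate so that proton transfer or reversal of the aldol on warming returns the simple adduct. Both come from the size of the two partners around lactone C3 and C4.
- Fallback: split the tandem into two isolated operations. Setting out from 24 and 5, the anion is added as before and the enolate is quenched with aqueous NH4Cl to give the 4,5-trans conjugate adduct F1. F1 is purified, enolised again with LDA in THF at −78 °C and treated with 7 under conditions optimised for the aldol alone, then quenched cold with AcOH. The sequence comes back to the route at 27.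

**Step 18.**
- What may go wrong: once the ring closure becomes reversible, the benzylic cation is captured by C5 or C7 of ring A in a six-membered carbocyclisation, and the trans preference at C2 erodes. The primary silyl ether may also be lost.
- Fallback: change the order so that ring A is deactivated and crowded during the cationic step. Setting out from 27, LiAlH4 gives the bis(phenylthio) triol F2. CSA in CH2Cl2 closes the tetrahydrofuran to F3 while the carbon next to ring A is still a fully substituted, electron-withdrawing dithioketal. Raney Ni then removes sulfur last and the sequence comes back at 30.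

**Step 13.**
- What may go wrong: Lewis-acid-promoted ionisation of the para-siloxybenzylic C2–O bond of the dihydrobenzofuran with capture by thiophenol, giving ring opening or epimerisation at C2, in competition with thioacetalisation.
- Fallback: build the dithioacetal without any acid. Setting out from 22, the primary alcohol is silylated first (TBSCl, imidazole) to aldehyde F4. NaBH4 gives benzylic alcohol F5. PhSSPh with PBu3 (Hata-type thioetherification) gives benzyl phenyl sulfide F6. Deprotonation with LDA (2.1 equiv) and sulfenylation with PhSSPh (1.0 equiv), followed by NH4Cl, comes back to the route at 24 and bypasses 23.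

**Step 6.**
- What may go wrong: sluggish opening of ethylene oxide by the di-ortho-substituted aryllithium, with return of 10 on work-up; a minor share of metalation beside the acetal is possible but less likely.
- Fallback: use a more reactive electrophile and reach the acid by oxidative cleavage. Setting out from 10 through 11, CuBr·SMe2 (cat.) and allyl bromide give allyl arene F7. K2OsO4·2H2O (cat.) with NaIO4 and 2,6-lutidine in dioxane–water (Lemieux–Johnson cleavage) gives arylacetaldehyde F8. Pinnick oxidation (NaClO2, NaH2PO4, 2-methyl-2-butene) comes back to the route at 13 and bypasses 12.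

## Further compounds

F1 | step 15 | (4S,5S)-4-[aryl-bis(phenylthio)methyl]-5-menthyloxydihydrofuran-2(3H)-one | O=C1C[C@H](C(Sc2ccccc2)(Sc2ccccc2)c2cc(OC)c3c(c2)O[C@H](c2ccc(O[Si](C(C)C)(C(C)C)C(C)C)c(OC)c2)[C@H]3CO[Si](C)(C)C(C)(C)C)[C@@H](O[C@H]2C[C@@H](C)CC[C@@H]2C(C)C)O1
F2 | step 18 | bis(phenylthio) triol from reduction of 27 | OC[C@@H](C(Sc1ccccc1)(Sc1ccccc1)c1cc(OC)c2c(c1)O[C@H](c1ccc(O[Si](C(C)C)(C(C)C)C(C)C)c(OC)c1)[C@H]2CO[Si](C)(C)C(C)(C)C)[C@@H](CO)[C@@H](O)c1ccc(OC)c(O[Si](C(C)C)(C(C)C)C(C)C)c1
F3 | step 18 | bis(phenylthio) analogue of 30 | COc1ccc([C@@H]2OC[C@@H](C(Sc3ccccc3)(Sc3ccccc3)c3cc(OC)c4c(c3)O[C@H](c3ccc(O[Si](C(C)C)(C(C)C)C(C)C)c(OC)c3)[C@H]4CO[Si](C)(C)C(C)(C)C)[C@H]2CO)cc1O[Si](C(C)C)(C(C)C)C(C)C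
F4 | step 13 | tert-butyldimethylsilyl ether of aldehyde 22 | O=Cc1cc(OC)c2c(c1)O[C@H](c1ccc(O[Si](C(C)C)(C(C)C)C(C)C)c(OC)c1)[C@H]2CO[Si](C)(C)C(C)(C)C
F5 | step 13 | 6-(hydroxymethyl) dihydrobenzofuran | OCc1cc(OC)c2c(c1)O[C@H](c1ccc(O[Si](C(C)C)(C(C)C)C(C)C)c(OC)c1)[C@H]2CO[Si](C)(C)C(C)(C)C
F6 | step 13 | 6-[(phenylthio)methyl] dihydrobenzofuran | c1ccc(cc1)SCc1cc(OC)c2c(c1)O[C@H](c1ccc(O[Si](C(C)C)(C(C)C)C(C)C)c(OC)c1)[C@H]2CO[Si](C)(C)C(C)(C)C
F7 | step 6 | 2-[4-allyl-3-methoxy-5-(methoxymethoxy)phenyl]-5,5-dimethyl-1,3-dioxane | C=CCc1c(OC)cc(cc1OCOC)C1OCC(C)(C)CO1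
F8 | step 6 | [4-(5,5-dimethyl-1,3-dioxan-2-yl)-2-methoxy-6-(methoxymethoxy)phenyl]acetaldehyde | O=CCc1c(OC)cc(cc1OCOC)C1OCC(C)(C)CO1
A1 | alternative 1 | 2-(dioxanyl)-3-triisopropylsilyloxy-5-(tetrahydrofuranylmethyl)phenol | COc1ccc([C@@H]2OC[C@@H](Cc3cc(O)c([C@@H]4COC(C)(C)O[C@H]4c4ccc(OCc5ccccc5)c(OC)c4)c(O[Si](C(C)C)(C(C)C)C(C)C)c3)[C@H]2CO[Si](C)(C)C(C)(C)C)cc1OCc1ccccc1
A2 | alternative 1 | 3-(tetrahydrofuranylmethyl)cyclobut-2-en-1-one | COc1ccc([C@@H]2OC[C@@H](CC3=CC(=O)C3)[C@H]2CO[Si](C)(C)C(C)(C)C)cc1OCc1ccccc1
A3 | alternative 1 | triisopropylsilyl ynol ether of the 4-aryl-2,2-dimethyl-1,3-dioxan-5-yl alkyne | CC(C)[Si](C(C)C)(C(C)C)OC#C[C@@H]1COC(C)(C)O[C@H]1c1ccc(OCc2ccccc2)c(OC)c1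
A4 | alternative 2 | bis(aryl acetate) of the target | COc1ccc([C@@H]2OC[C@@H](Cc3cc(OC)c4c(c3)O[C@H](c3ccc(OC(C)=O)c(OC)c3)[C@H]4CO)[C@H]2CO)cc1OC(C)=O
A5 | alternative 2 | dibenzylbutanediol bis(aryl acetate) | OC[C@@H](Cc1cc(OC)c2c(c1)O[C@H](c1ccc(OC(C)=O)c(OC)c1)[C@H]2CO)[C@H](Cc1ccc(OC)c(OC(C)=O)c1)CO
A6 | alternative 3 | methyl (2S,3S)-trans-6-benzyloxy-4-methoxy-2-aryl-2,3-dihydrobenzofuran-3-carboxylate | COc1cc(OCc3ccccc3)cc2c1[C@H](C(=O)OC)[C@@H](c1ccc(O[Si](C(C)C)(C(C)C)C(C)C)c(OC)c1)O2
A7 | alternative 3 | (S)-7-benzyloxy-5-methoxy-2-[3-methoxy-4-(triisopropylsilyloxy)phenyl]chroman-4-one | COc1cc(OCc2ccccc2)cc2O[C@@H](CC(=O)c12)c1ccc(O[Si](C(C)C)(C(C)C)C(C)C)c(OC)c1
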